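**Retrosynthetic overview**
1. End game: the C11 hydroxyl comes from a C11 methyl ether (oxidative demethylation to the 11,14-quinone, then reduction). Ring B is closed last by Friedel–Crafts acylation C7→C8.
2. Ring A and the δ-lactone are made together by a tethered Favorskii contraction of a seven-membered 2-bromo-2-methyl ketone, in which the future C19 is still a ring member between C3 and C4.
3. Enabling feature: the C19 carbonyl on quaternary C4 sits 1,3-diaxial to the C20–O arm on C10. With C19 written back into the carbocycle, the C20 alkoxide reaches it through a six-membered hemiketal, so contraction expels C19 as the lactone carbonyl and creates C4 (methyl plus carboxyl) cis to C20.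
4. The seven-membered ketone comes from a cyclohexenone: C9–C10 by Cu-catalysed asymmetric conjugate addition, C4 by dibromocarbene ring expansion, C18 by Negishi coupling, C5–C6 by Mukaiyama–Michael addition.
5. Ring order: ring C (arene, bought) → carrier cyclohexanone → cycloheptenone → ring A and lactone ring (key step) → ring B.

Key step: step 12

Remark: C-locants are the abietane locants of the target; Ar = 2,3-dimethoxy-4-(propan-2-yl)-5-[tri(propan-2-yl)silyloxy]phenyl, TBS = tert-butyl(dimethyl)silyl, TIPS = tri(propan-2-yl)silyl, TMS = trimethylsilyl; in step 7 the ligand antipode that gives the (R) centre is used.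

Step 1
Reactants: 1 3,4-dimethoxyphenol
Product: 2 4-(methoxymethoxy)-1,2-dimethoxybenzene
Conditions: NaH, THF/DMF, 0 °C; MOMCl, 0 °C to rt
Reagents that add atoms: chloromethyl methyl ether, COCCl
Why: O-alkylation of the sodium phenoxide (Williamson ether synthesis) installs the MOM acetal that directs the metalation of step 2.

Step 2
Reactants: 2 4-(methoxymethoxy)-1,2-dimethoxybenzene
Product: 4 2-[2,3-dimethoxy-6-(methoxymethoxy)phenyl]propan-2-ol, via aryllithium 3 (not isolated)
Conditions: n-BuLi, THF, 0 °C; acetone, −78 °C to rt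
Reagents that add atoms: acetone, CC(C)=O
Why: Directed ortho-metalation should occur at the one C–H flanked by the OMOM and OMe groups, and 1,2-addition of the aryllithium to acetone places the three isopropyl carbons on the future C13.

Step 3
Reactants: 4 2-[2,3-dimethoxy-6-(methoxymethoxy)phenyl]propan-2-ol
Product: 5 3,4-dimethoxy-2-(propan-2-yl)phenol
Conditions: Et3SiH, CF3CO2H, CH2Cl2, 0 °C to rt
Reagents that add atoms: none
Why: Ionic hydrogenation: the acid ionises the doubly ortho-oxygenated tertiary benzylic alcohol, the silane reduces the cation, and the same acid cleaves the MOM acetal.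

Step 4
Reactants: 5 3,4-dimethoxy-2-(propan-2-yl)phenol
Product: 6 [3,4-dimethoxy-2-(propan-2-yl)phenoxy]tri(propan-2-yl)silane
Conditions: NaH, THF, 0 °C; i-Pr3SiCl, rt
Reagents that add atoms: chlorotri(propan-2-yl)silane, CC(C)[Si](Cl)(C(C)C)C(C)C
Why: Silylation of the phenoxide gives a bulky, non-coordinating OTIPS group that blocks C8, so the later metalation can only be directed by the C11 methoxy group to C9.

Step 5
Reactants: 7 (3-methoxyphenyl)methanol
Product: 9 3-(hydroxymethyl)cyclohex-2-en-1-one, via dihydroanisole 8 (not isolated)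
Conditions: Li, NH3 (l), t-BuOH, THF, −78 °C; then 2 M HCl, THF, rt
Reagents that add atoms: water, O
Why: Birch reduction of the anisole ring (benzylic alcohol protected as its alkoxide) gives the 2,5-dihydroanisole, whose enol ether is hydrolysed and whose double bond moves into conjugation.

Step 6
Reactants: 9 3-(hydroxymethyl)cyclohex-2-en-1-one
Product: 10 3-{[tert-butyl(dimethyl)silyl]oxymethyl}cyclohex-2-en-1-one
Conditions: t-BuMe2SiCl, imidazole, DMF, rt
Reagents that add atoms: tert-butyl(chloro)dimethylsilane, CC(C)(C)[Si](C)(C)Cl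
Why: Standard silylation of the primary alcohol protects the future C20 oxygen until the key step.

Step 7
Reactants: 6 [3,4-dimethoxy-2-(propan-2-yl)phenoxy]tri(propan-2-yl)silane; 10 3-{[tert-butyl(dimethyl)silyl]oxymethyl}cyclohex-2-en-1-one
Product: 14 tert-butyl({(1R)-1-Ar-3-[(trimethylsilyl)oxy]cyclohex-2-en-1-yl}methoxy)dimethylsilane, via aryllithium 11 (not isolated), via arylalane 12 (not isolated), via aluminium enolate 13 (not isolated)
Conditions: 6, n-BuLi, TMEDA, Et2O, 0 °C to rt; Me2AlCl, −78 to 0 °C; then 10, Cu(O2CC4H3S) (copper thiophene-2-carboxylate, 10 mol %), chiral phosphinamine ligand of the SimplePhos type (11 mol %), Et2O, −30 °C; then TMSOTf, −78 to 0 °C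
Reagents that add atoms: trimethylsilyl trifluoromethanesulfonate, C[Si](C)(C)OS(=O)(=O)C(F)(F)F
Why: Methoxy-directed ortho-lithiation at C9, transmetalation to aluminium and copper-catalysed asymmetric conjugate addition of the aryl alane to the β-substituted enone should create the C10 quaternary centre (face chosen by the chiral ligand), and O-silylation of the aluminium enolate fixes the enol ether on the C5 side.

Step 8
Reactants: 14 tert-butyl({(1R)-1-Ar-3-[(trimethylsilyl)oxy]cyclohex-2-en-1-yl}methoxy)dimethylsilane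
Product: 16 (4R)-4-Ar-2-bromo-4-{[tert-butyl(dimethyl)silyl]oxymethyl}cyclohept-2-en-1-one, via dibromocyclopropane 15 (not isolated)
Conditions: CHBr3, KOt-Bu, pentane, −30 to 0 °C; then toluene, 90 °C
Reagents that add atoms: bromoform, BrC(Br)Br
Why: Dibromocarbene adds to the electron-rich silyl enol ether, and thermal cyclopropyl-to-allyl cation opening with loss of bromide and the silyl group inserts the future C4 between C19 and C5 (one-carbon ring expansion of silyl enol ethers to 2-halocycloalk-2-enones).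

Step 9
Reactants: 16 (4R)-4-Ar-2-bromo-4-{[tert-butyl(dimethyl)silyl]oxymethyl}cyclohept-2-en-1-one
Product: 17 (4R)-4-Ar-2-methyl-4-{[tert-butyl(dimethyl)silyl]oxymethyl}cyclohept-2-en-1-one
Conditions: MeZnCl, Pd(PPh3)4 (5 mol %), THF, rt
Reagents that add atoms: methylzinc chloride, C[Zn]Cl
Why: Negishi coupling of the α-bromoenone places the C18 methyl group on C4 without touching the enone or the silyl ethers.

Step 10
Reactants: 18 tert-butyl acetate
Product: 20 tert-butyl[(1-tert-butoxyethenyl)oxy]dimethylsilane, via lithium enolate 19 (not isolated)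
Conditions: LiN(i-Pr)2, THF, −78 °C; t-BuMe2SiCl, DMPU, −78 °C to rt
Reagents that add atoms: tert-butyl(chloro)dimethylsilane, CC(C)(C)[Si](C)(C)Cl
Why: O-silylation of the ester enolate gives the ketene silyl acetal that carries C6 and C7 as a tert-butyl ester, which is inert to the alkoxide of the key step.

Step 11
Reactants: 17 (4R)-4-Ar-2-methyl-4-{[tert-butyl(dimethyl)silyl]oxymethyl}cyclohept-2-en-1-one; 20 tert-butyl[(1-tert-butoxyethenyl)oxy]dimethylsilane
Product: 22 tert-butyl 2-[(1R,7R)-7-Ar-2-bromo-2-methyl-3-oxo-7-{[tert-butyl(dimethyl)silyl]oxymethyl}cycloheptyl]acetate (both C4 epimers; 5R,10R in abietane locants), via silyl enol ether 21 (not isolated)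
Conditions: (CF3SO2)2NH (5 mol %), CH2Cl2, −78 °C; then NBS, THF, −78 to 0 °C
Reagents that add atoms: N-bromosuccinimide, O=C1CCC(=O)N1Br
Why: Mukaiyama–Michael addition under silyl triflimide catalysis should attack C5 anti to the aryl group on the neighbouring C10 (cis to the CH2OTBS arm), which sets C5; silyl transfer gives the C19–C4 enol ether, which NBS brominates regiospecifically at C4.

Step 12
Reactants: 22 tert-butyl 2-[(1R,7R)-7-Ar-2-bromo-2-methyl-3-oxo-7-{[tert-butyl(dimethyl)silyl]oxymethyl}cycloheptyl]acetate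
Product: 24 tert-butyl 2-[(1S,5R,9R)-5-[5-hydroxy-2,3-dimethoxy-4-(propan-2-yl)phenyl]-1-methyl-2-oxo-3-oxabicyclo[3.3.1]nonan-9-yl]acetate (4S,5R,10R in abietane locants), via bromo ketone diol 23 (not isolated)
Conditions: Bu4NF (3 equiv), THF, 0 °C to rt, argon; H2O work-up
Reagents that add atoms: none
Why: Fluoride removes both silyl groups; the C20 alkoxide adds to the C19 ring ketone through a six-membered hemiketal and C3 shifts from C19 to C4 with loss of bromide (semibenzilic path), or, after enolisation at C3, the oxyallyl/cyclopropanone spanning C3–C19–C4 is captured by the same alkoxide and opens to the less substituted C3 carbanion, and both paths give the same lactone. The closest known reaction type is the Favorskii ring contraction of 2-halo-2-methylcycloalkanones with alkoxides to 1-methylcycloalkanecarboxylates, here with the alkoxide tethered. Ring A closes by the 1,2-shift that forms C3–C4 (contraction of the seven-membered ketone with C19 expelled), and the δ-lactone ring closes by 6-exo-trig addition of the C20 oxygen to the C19 carbonyl. The only new stereocentre, C4, is set by the tether: C19 stays bonded to an oxygen delivered from the face of C10 that carries C20, so C19 and C20 end up cis whatever the bromide configuration, while C5 and C10 are untouched. The step needs C19 to stay on C4 and must outrun E2 loss of HBr; the first is secured because the tertiary C4 keeps the carboxyl while the secondary C3 carbanion leaves, the second by six-membered intramolecular delivery of the nucleophile, and the tert-butyl ester keeps the alkoxide from being diverted to C7.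

Step 13
Reactants: 24 tert-butyl 2-[(1S,5R,9R)-5-[5-hydroxy-2,3-dimethoxy-4-(propan-2-yl)phenyl]-1-methyl-2-oxo-3-oxabicyclo[3.3.1]nonan-9-yl]acetate
Product: 26 (4S,5R,10R)-14-hydroxy-11,12-dimethoxy-7-oxoabieta-8,11,13-trien-19,20-olide, via carboxylic acid 25 (not isolated)
Conditions: CF3CO2H, CH2Cl2, rt; evaporate; then P2O5/MeSO3H (Eaton's reagent), rt
Reagents that add atoms: none
Why: Acidolysis of the tert-butyl ester and intramolecular Friedel–Crafts acylation at C8, the only free aromatic position and ortho to the C14 hydroxyl, should close ring B and deliver the C7 ketone, with the trans ring fusion already fixed by C5 and C10.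

Step 14
Reactants: 26 (4S,5R,10R)-14-hydroxy-11,12-dimethoxy-7-oxoabieta-8,11,13-trien-19,20-olide
Product: 28 (4S,5R,10R)-11,14-dihydroxy-12-methoxy-7-oxoabieta-8,11,13-trien-19,20-olide (CNP0159814.2), via quinone 27 (not isolated)
Conditions: PhI(OAc)2, MeCN/H2O, 0 °C; then aq. Na2S2O4, rt
Reagents that add atoms: water, O
Why: Oxidative demethylation of the para-methoxyphenol gives the 11,14-quinone with loss of methanol, and dithionite reduction returns the hydroquinone, which frees the C11 hydroxyl and leaves the C12 methyl ether in place.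

**Compound list**
1 | 3,4-dimethoxyphenol | COc1ccc(O)cc1OC | starting material
2 | 4-(methoxymethoxy)-1,2-dimethoxybenzene | COCOc1ccc(OC)c(OC)c1 | intermediate
3 | [2,3-dimethoxy-6-(methoxymethoxy)phenyl]lithium | [Li]c1c(OCOC)ccc(OC)c1OC | intermediate
4 | 2-[2,3-dimethoxy-6-(methoxymethoxy)phenyl]propan-2-ol | COCOc1ccc(OC)c(OC)c1C(C)(C)O | intermediate
5 | 3,4-dimethoxy-2-(propan-2-yl)phenol | CC(C)c1c(O)ccc(OC)c1OC | intermediate
6 | [3,4-dimethoxy-2-(propan-2-yl)phenoxy]tri(propan-2-yl)silane | CC(C)c1c(O[Si](C(C)C)(C(C)C)C(C)C)ccc(OC)c1OC | intermediate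
7 | (3-methoxyphenyl)methanol | COc1cccc(CO)c1 | starting material
8 | (5-methoxycyclohexa-1,4-dien-1-yl)methanol | COC1=CCC=C(CO)C1 | intermediate
9 | 3-(hydroxymethyl)cyclohex-2-en-1-one | O=C1C=C(CO)CCC1 | intermediate
10 | 3-{[tert-butyl(dimethyl)silyl]oxymethyl}cyclohex-2-en-1-one | O=C1C=C(CO[Si](C)(C)C(C)(C)C)CCC1 | intermediate
11 | {2,3-dimethoxy-4-(propan-2-yl)-5-[tri(propan-2-yl)silyloxy]phenyl}lithium | [Li]c1cc(O[Si](C(C)C)(C(C)C)C(C)C)c(C(C)C)c(OC)c1OC | intermediate
12 | {2,3-dimethoxy-4-(propan-2-yl)-5-[tri(propan-2-yl)silyloxy]phenyl}dimethylalumane | C[Al](C)c1cc(O[Si](C(C)C)(C(C)C)C(C)C)c(C(C)C)c(OC)c1OC | intermediate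
13 | dimethylaluminium (3R)-3-Ar-3-{[tert-butyl(dimethyl)silyl]oxymethyl}cyclohex-1-en-1-olate | C[Al](C)OC1=C[C@](c2cc(O[Si](C(C)C)(C(C)C)C(C)C)c(C(C)C)c(OC)c2OC)(CO[Si](C)(C)C(C)(C)C)CCC1 | intermediate
14 | tert-butyl({(1R)-1-Ar-3-[(trimethylsilyl)oxy]cyclohex-2-en-1-yl}methoxy)dimethylsilane | C[Si](C)(C)OC1=C[C@](c2cc(O[Si](C(C)C)(C(C)C)C(C)C)c(C(C)C)c(OC)c2OC)(CO[Si](C)(C)C(C)(C)C)CCC1 | intermediate
15 | (5R)-5-Ar-7,7-dibromo-5-{[tert-butyl(dimethyl)silyl]oxymethyl}-1-[(trimethylsilyl)oxy]bicyclo[4.1.0]heptane (cyclopropane diastereomers) | C[Si](C)(C)OC12CCC[C@@](c3cc(O[Si](C(C)C)(C(C)C)C(C)C)c(C(C)C)c(OC)c3OC)(CO[Si](C)(C)C(C)(C)C)C1C2(Br)Br | intermediate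
16 | (4R)-4-Ar-2-bromo-4-{[tert-butyl(dimethyl)silyl]oxymethyl}cyclohept-2-en-1-one | O=C1CCC[C@@](c2cc(O[Si](C(C)C)(C(C)C)C(C)C)c(C(C)C)c(OC)c2OC)(CO[Si](C)(C)C(C)(C)C)C=C1Br | intermediate
17 | (4R)-4-Ar-2-methyl-4-{[tert-butyl(dimethyl)silyl]oxymethyl}cyclohept-2-en-1-one | O=C1CCC[C@@](c2cc(O[Si](C(C)C)(C(C)C)C(C)C)c(C(C)C)c(OC)c2OC)(CO[Si](C)(C)C(C)(C)C)C=C1C | intermediate
18 | tert-butyl acetate | CC(=O)OC(C)(C)C | starting material
19 | lithium 1-tert-butoxyethen-1-olate | [Li]OC(=C)OC(C)(C)C | intermediate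
20 | tert-butyl[(1-tert-butoxyethenyl)oxy]dimethylsilane | C=C(OC(C)(C)C)O[Si](C)(C)C(C)(C)C | intermediate
21 | tert-butyl 2-[(1R,7R)-7-Ar-2-methyl-3-{[tert-butyl(dimethyl)silyl]oxy}-7-{[tert-butyl(dimethyl)silyl]oxymethyl}cyclohept-2-en-1-yl]acetate | CC1=C(O[Si](C)(C)C(C)(C)C)CCC[C@@](c2cc(O[Si](C(C)C)(C(C)C)C(C)C)c(C(C)C)c(OC)c2OC)(CO[Si](C)(C)C(C)(C)C)[C@H]1CC(=O)OC(C)(C)C | intermediate
22 | tert-butyl 2-[(1R,7R)-7-Ar-2-bromo-2-methyl-3-oxo-7-{[tert-butyl(dimethyl)silyl]oxymethyl}cycloheptyl]acetate (both C4 epimers) | CC1(Br)C(=O)CCC[C@@](c2cc(O[Si](C(C)C)(C(C)C)C(C)C)c(C(C)C)c(OC)c2OC)(CO[Si](C)(C)C(C)(C)C)[C@H]1CC(=O)OC(C)(C)C | intermediate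
23 | tert-butyl 2-[(1R,7R)-2-bromo-7-(hydroxymethyl)-7-[5-hydroxy-2,3-dimethoxy-4-(propan-2-yl)phenyl]-2-methyl-3-oxocycloheptyl]acetate (both C4 epimers) | CC1(Br)C(=O)CCC[C@@](c2cc(O)c(C(C)C)c(OC)c2OC)(CO)[C@H]1CC(=O)OC(C)(C)C | intermediate
24 | tert-butyl 2-[(1S,5R,9R)-5-[5-hydroxy-2,3-dimethoxy-4-(propan-2-yl)phenyl]-1-methyl-2-oxo-3-oxabicyclo[3.3.1]nonan-9-yl]acetate | CC(C)(C)OC(=O)C[C@@H]1[C@@]2(c3cc(O)c(C(C)C)c(OC)c3OC)CCC[C@]1(C)C(=O)OC2 | intermediate
25 | 2-[(1S,5R,9R)-5-[5-hydroxy-2,3-dimethoxy-4-(propan-2-yl)phenyl]-1-methyl-2-oxo-3-oxabicyclo[3.3.1]nonan-9-yl]acetic acid | OC(=O)C[C@@H]1[C@@]2(c3cc(O)c(C(C)C)c(OC)c3OC)CCC[C@]1(C)C(=O)OC2 | intermediate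
26 | (4S,5R,10R)-14-hydroxy-11,12-dimethoxy-7-oxoabieta-8,11,13-trien-19,20-olide | COc1c(OC)c2c(c(O)c1C(C)C)C(=O)C[C@@H]1[C@]23CCC[C@]1(C)C(=O)OC3 | intermediate
27 | (4S,5R,10R)-12-methoxy-7,11,14-trioxoabieta-8,12-dien-19,20-olide | COC1=C(C(C)C)C(=O)C2=C(C1=O)[C@]34CCC[C@](C)(C(=O)OC3)[C@@H]4CC2=O | intermediate
28 | (4S,5R,10R)-11,14-dihydroxy-12-methoxy-7-oxoabieta-8,11,13-trien-19,20-olide (CNP0159814.2) | COc1c(O)c2c(c(O)c1C(C)C)C(=O)C[C@@H]1[C@]23CCC[C@]1(C)C(=O)OC3 | target

**Step count and risks**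
Total steps: 14. Longest linear sequence: 11 steps (steps 1–4, 7–9, 11–14, from 3,4-dimethoxyphenol); steps 5–6 and step 10 are side branches.

Step 12 (key step). What may go wrong: base-induced loss of HBr from the tertiary α-bromo ketone outruns addition of the tethered alkoxide, or one C4 epimer is diverted to an epoxy ether. Fallback with a cationic instead of an anionic trigger, setting out from 22: HF·pyridine in THF/pyridine at 0 °C should remove only the primary TBS ether and give the hydroxy bromo ketone F1, in equilibrium with its six-membered cyclic hemiketal. AgBF4 with 2,6-di-tert-butylpyridine in CH2Cl2 then abstracts bromide, and the hemiketal undergoes the semipinacol (quasi-Favorskii) shift of C3 to C4 to give the aryl-silylated lactone F2. Bu4NF removes the TIPS group, and the route is rejoined at 24.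

Step 11. What may go wrong: slow addition to the hindered, α-methylated enone, or poor facial selectivity at C5 through approach syn to the aryl group. Fallback by tethered delivery from C20, setting out from 17: HF·pyridine gives the primary alcohol F3, and bromoacetyl bromide/pyridine gives the bromoacetate F4. SmI2 in THF at −78 °C effects an intramolecular Reformatsky-type conjugate addition that closes a six-membered lactone, so C6 is necessarily cis to C20; the samarium enolate is brominated in the same flask with NBS to give the bromo keto lactone F5. Bu4NF and then aqueous LiOH remove the aryl silyl group and open the δ-lactone; the freed C20 alkoxide enters the same ring contraction, and acidification should give acid 25, where the route is rejoined.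

Step 8. What may go wrong: loss of the silyl enol ether to alkoxide, or sluggish carbene addition next to the quaternary centre and incomplete ring opening. Fallback by radical ring expansion, setting out from 14: Et2Zn/CH2I2 (Simmons–Smith) gives the siloxycyclopropane F6. FeCl3 in DMF followed by NaOAc in MeOH (Saegusa–Ito ring expansion by β-scission of the cyclopropyloxy radical and loss of HCl) gives the cycloheptenone F7. I2/pyridine gives the α-iodoenone F8, and Negishi coupling with MeZnCl/Pd(PPh3)4 rejoins the route at 17.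

Further compounds
F1 | step 12 | tert-butyl 2-[(1R,7R)-7-Ar-2-bromo-7-(hydroxymethyl)-2-methyl-3-oxocycloheptyl]acetate (both C4 epimers) | CC1(Br)C(=O)CCC[C@@](c2cc(O[Si](C(C)C)(C(C)C)C(C)C)c(C(C)C)c(OC)c2OC)(CO)[C@H]1CC(=O)OC(C)(C)C
F2 | step 12 | tert-butyl 2-[(1S,5R,9R)-5-Ar-1-methyl-2-oxo-3-oxabicyclo[3.3.1]nonan-9-yl]acetate | CC(C)(C)OC(=O)C[C@@H]1[C@@]2(c3cc(O[Si](C(C)C)(C(C)C)C(C)C)c(C(C)C)c(OC)c3OC)CCC[C@]1(C)C(=O)OC2
F3 | step 11 | (4R)-4-Ar-4-(hydroxymethyl)-2-methylcyclohept-2-en-1-one | O=C1CCC[C@@](c2cc(O[Si](C(C)C)(C(C)C)C(C)C)c(C(C)C)c(OC)c2OC)(CO)C=C1C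
F4 | step 11 | [(1R)-1-Ar-3-methyl-4-oxocyclohept-2-en-1-yl]methyl 2-bromoacetate | O=C1CCC[C@@](c2cc(O[Si](C(C)C)(C(C)C)C(C)C)c(C(C)C)c(OC)c2OC)(COC(=O)CBr)C=C1C
F5 | step 11 | (5R,10R)-configured 2-bromo-2-methylcycloheptanone cis-fused to the δ-lactone C7(=O)–O–C20, aryl TIPS ether (both C4 epimers) | CC1(Br)C(=O)CCC[C@@]2(c3cc(O[Si](C(C)C)(C(C)C)C(C)C)c(C(C)C)c(OC)c3OC)COC(=O)C[C@@H]12
F6 | step 8 | (5R)-5-Ar-5-{[tert-butyl(dimethyl)silyl]oxymethyl}-1-[(trimethylsilyl)oxy]bicyclo[4.1.0]heptane (cyclopropane diastereomers) | C[Si](C)(C)OC12CCC[C@@](c3cc(O[Si](C(C)C)(C(C)C)C(C)C)c(C(C)C)c(OC)c3OC)(CO[Si](C)(C)C(C)(C)C)C1C2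
F7 | step 8 | (4R)-4-Ar-4-{[tert-butyl(dimethyl)silyl]oxymethyl}cyclohept-2-en-1-one | O=C1CCC[C@@](c2cc(O[Si](C(C)C)(C(C)C)C(C)C)c(C(C)C)c(OC)c2OC)(CO[Si](C)(C)C(C)(C)C)C=C1
F8 | step 8 | (4R)-4-Ar-2-iodo-4-{[tert-butyl(dimethyl)silyl]oxymethyl}cyclohept-2-en-1-one | O=C1CCC[C@@](c2cc(O[Si](C(C)C)(C(C)C)C(C)C)c(C(C)C)c(OC)c2OC)(CO[Si](C)(C)C(C)(C)C)C=C1I
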